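The vessel was closed, stirred and isothermal, and from flask to flask I changed the substrate charged while partner, reagent and capture agent stayed the same.

the same everywhere: partner 0.420 M; reagent 0.440 M; capture agent 0.0400 M; time 3.0 h

| charge | substrate |
|---|---|
| north | 0.25 M |
| east | 0.40 M |
| north-east | 0.60 M |
| west | 1.0 M |

    reagent + partner → second intermediate (k1 = 0.036 M⁻¹ min⁻¹)
    open intermediate + capture agent → trapped intermediate (k2 = 1.1 M⁻¹ min⁻¹)
    open intermediate + second intermediate → target (k3 = 0.077 M⁻¹ min⁻¹)
    substrate + reagent → open intermediate (k4 = 0.052 M⁻¹ min⁻¹)
    2 open intermediate → homo product (k5 = 0.11 M⁻¹ min⁻¹)

- in percentages every species weighs as the substrate in it: one homo product counts as two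
- two of one species on the left: rate k times its square, two consumed each time
- "hardly changes" means that all values lie within two and a half points (for a concentration: within two and a half percent of the largest)
- run time (north): 3.0 h

1. [target] at the end for north, east, north-east, west, in this order
2. the course of these numbers from the first flask to the last (rises all the way / falls all the way / falls, then rises / rises, then falls / hardly changes)

Substrate and partner both draw on the reagent, which is the limiting reagent in north, since its charge is smaller than theirs together. Reagent stands in both of their rates, so it cancels from the ratio, and neither capture nor homo coupling touches substrate or partner. Hence the fraction of partner left equals the fraction of substrate left raised to one number, the constant of the partner step over that of the substrate step. This is the selectivity factor, 0.692. Multiplied by partner over substrate, it gives the divide of the reagent at the start: 1.16 in north, 0.727 in east, 0.485 in north-east and 0.291 in west.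

I then reckoned two extreme versions. In the first I froze that divide and let the reagent be spent, since in north 3.0 h is longer than its half-life of 0.76 h by the partner step. Capture agent took its 0.0400 M of open intermediate, and the rest met second intermediate at once, so the target was the smaller arm. That gave figures of 0.163 M, 0.185 M, 0.144 M and 0.0991 M. In the second version I held the two intermediates equal, so the target took a share 0.259 of what left the open intermediate, the rest going to homo product. Applied to the open intermediate left after capture, that gave 0.0422 M for north and 0.0780 M for west. Both versions froze the divide and took the run as finished, so I held them as rough marks and not as bounds. The figures of the first version were highest in east, and their course, a rise and then a fall, was what I committed to.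

The forecast gave 0.065 M, 0.074 M, 0.068 M and 0.056 M, so rises, then falls, holding that at high substrate “the reagent is diverted from the partner”.

The flasks gave 0.0662 M, 0.0734 M, 0.0689 M and 0.0542 M, so rises, then falls, with the turn read near 0.41 M. In north after 3.00 h, 7.13 % of the reagent remained, with substrate at 30.6 % and partner at 44.0 %. The selectivity factor applied to that substrate figure gives 44.1 % of partner. In west, substrate stood at 66.4 %, which the same power turns into 75.3 %, and the partner there stood at 75.3 %.

(The constants used here are made up; no experiment stands behind them.)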